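Per minute is the unit of the rates I read here, and it cancels when I divide one rate by another, so that is what I do.

in all of them: left-handed substrate 0.11 M; right-handed substrate 0.11 M; free catalyst 0.47 mol%

| flask | partner | remark | time |
|---|---|---|---|
| zeta | 2.5 equiv | the very flask that is asked about, followed so far |  |
| flask | 2.50 equiv |  | 40 min |

zeta run (percent of the left-handed substrate and right-handed substrate together charged)

| time / min | left-handed substrate / % | left-handed product / % |
|---|---|---|
| 0.417 | 46.0 | 3.6 |
| 1.33 | 40.5 | 9.8 |
| 2.50 | 35.2 | 16.7 |
| 3.00 | 34.8 | 17.5 |
| 5.00 | 31.2 | 23.2 |
| 6.00 | 29.3 | 24.7 |
| 8.00 | 28.0 | 27.6 |

(each reading ± 0.5 percentage points)

- free catalyst is single-handed; left-handed substrate and right-handed substrate are mirror images of each other, charged as a racemate, each of them at the stated concentration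
- the reaction counts as stopped when no species that holds the left-handed substrate and right-handed substrate together changes by six tenths of a point or more over the second half of the time

1. why nothing more happens at 40 min, or that something still does (all of the left-handed substrate has reacted / forward and back rates have come level / it is still moving / the partner has run out first / no working catalyst is left)
2. how much of the left-handed substrate and right-handed substrate together has reacted by 40 min
3. how much left-handed product there is at 40 min, in percent of the left-handed substrate and right-handed substrate together charged
4. how much right-handed substrate there is at 40 min, in percent of the left-handed substrate and right-handed substrate together charged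
5. how much right-handed product there is at 40 min, in percent of the left-handed substrate and right-handed substrate together charged

The readings follow the very flask asked about. Let w be the gain rate of left-handed product divided by c(left-handed substrate). Early on w is 0.155 /min, and late it is 0.0495 /min, so it fades at 0.226 /min. I assume the partner is what fades, though a dying catalyst would look alike here. At that pace the partner keeps 0.0119 % of its charge by 40 min, so I expect a stop with substrate left.

Starting w over the fade gives a reach without time, 0.953. Past the last reading 0.156 of it remains, which lifts the left-handed product to 32.0 %.

The right-handed side is unseen. But if both substrates fall together, the crossing equals the difference of the two products divided by two. So the gain of left-handed substrate plus product, over the gain of left-handed product, is a ratio ρ, and one minus twice ρ is the right-to-left ratio. From 5.00 min to 8.00 min, ρ is 0.273, so the ratio is 0.455. The substrate pool then falls by the exponential of minus reach times the mean of one and that ratio, which gives 50.0 % conversion.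

The weak link is ρ, a gain of 1.2 percentage points read with scatter 0.5 points. Averaging the readings in pairs, 2.50 min with 3.00 min and 6.00 min with 8.00 min, gives ρ 0.298. The right-to-left ratio 0.403 is then a selectivity factor of 2.48. I commit to a partner-starved stop, conversion 48.8 %, right-handed substrate 25.6 %, right-handed product 16.8 %.

The forecast differs from me on the stop and on the right-handed product: it is still moving, 40 % reacted, 32 %, 30 % and 8 %, “guessing selectivity near 20 gives about 8%”.

The flask gives: the partner has run out first, conversion 46.7 %, left-handed product 31.4 %, right-handed substrate 26.7 %, right-handed product 15.3 %.

    partner → decomposed reagent (k = 0.00235 /s)
    partner + free catalyst + left-handed substrate → free catalyst + left-handed product (k = 23.8 /M²/s)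
    left-handed substrate ⇌ right-handed substrate (k = 0.00204 /s)
    free catalyst → spent catalyst (k = 9.74 × 10⁻⁶ /s)
    partner + free catalyst + right-handed substrate → free catalyst + right-handed product (k = 10.3 /M²/s)

At 40.0 min the partner keeps 0.025 % of its charge, less than the 53 % kept by the right-handed substrate. My right-to-left ratio turns 31.4 % of left-handed product into 12.7 % of right-handed product here, against 15.3 % in the flask. In the flask with 0.28 mol% of free catalyst it turns 24.0 % into 9.67 %, and that flask holds 11.2 %.

The runs stem from a simulated flask for substances that don't exist; the scatter is artificial.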